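**Retrosynthetic overview**

1. Target ⇒ (desilylation; acetyl → isopropenyl → isopropyl) cyclohexenyl methyl ketone ⇒ Diels–Alder reaction of methyl vinyl ketone with the terminal diene (C4–C7) of a core-bound (2E,4E)-2,6-bis(silyloxymethyl)hepta-2,4,6-trienoate.
2. Enabling feature: in the cyclohexene of the acyl half the C=C lies between C2 (CH) and C3 (C–CH2OH), the ring bonds C1–C6 and C4–C5 are both β to it, and the trans stereocentres C1 (propenoate arm) and C6 (isopropyl) are vicinal. This is a 4-acylcyclohexene retron; the fully substituted C2 of the trienoate blocks its inner diene.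
3. Triene ester ⇒ Yamaguchi esterification of the trienoic acid (Heck coupling, then oxa-Michael/Horner–Wadsworth–Emmons) with the primary hydroxyl of the bicyclic diol lactone.
4. Core ⇒ oxepinone by ring-closing metathesis (C4=C5); C9 carbinol by Corey–Chaykovsky epoxidation and opening; substituents by vinyl cuprate/formaldehyde coupling on (R)-4-isopropylcyclohexenone.
5. Ring order: core cyclohexane (step 2) → oxepinone (step 11) → cyclohexene of the acyl half (step 19).

Key step: step 19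

Remark on locants and one assumption: the core is numbered as 2-benzoxepine (C1 lactone carbonyl, O2, C3, C4, C5, C5a, C6 isopropyl carbon, C7, C8, C9 carbinol carbon, C9a). The cyclohexene of the acyl half is numbered C1 (CH bearing the propenoate), C2, C3 (C–CH2O), C4, C5, C6. The catalyst antipodes named in steps 1 and 19 are those predicted by the usual face-shielding models; if correlation shows the opposite sense, the enantiomeric catalyst is used with no other change.

**Route**

Step 1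
Reactants: 1 3-methylbutanal; 2 but-3-en-2-one (methyl vinyl ketone)
Product: 3 (2R)-5-oxo-2-(propan-2-yl)hexanal
Conditions: (R)-2-(methoxydiphenylmethyl)pyrrolidine (5 mol %), ethyl 3,4-dihydroxybenzoate (20 mol %), neat, 4 °C
Reagents that add atoms: none
Why: Enamine-catalysed Michael addition of an aldehyde to a vinyl ketone, in which the diarylmethyl group of the (R)-catalyst shields one face of the (E)-enamine so that the enone should add to the other face and set the isopropyl-bearing centre as (R).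

Step 2
Reactants: 3 (2R)-5-oxo-2-(propan-2-yl)hexanal
Product: 4 (4R)-4-(propan-2-yl)cyclohex-2-en-1-one ((R)-cryptone)
Conditions: KOH (0.1 M aq., 10 mol %), n-Bu4NOH (cat.), Et2O/THF/H2O, reflux, short contact
Reagents that add atoms: none
Why: Intramolecular aldol condensation of the 1,5-keto aldehyde (methyl ketone onto aldehyde) closes the cyclohexenone, and dilute base with short contact should limit enolisation of the α-branched aldehyde so that the stereocentre is carried over.

Step 3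
Reactants: 4 (4R)-4-(propan-2-yl)cyclohex-2-en-1-one
Product: 6 (2R,3R,4R)-3-ethenyl-2-(hydroxymethyl)-4-(propan-2-yl)cyclohexan-1-one, via bromomagnesium enolate 5 (not isolated)
Conditions: CH2=CHMgBr (1.3 equiv), CuBr·SMe2 (10 mol %), THF, −78 °C; then CH2O (g), −78 → −30 °C; aq. NH4Cl
Reagents that add atoms: vinylmagnesium bromide, C=C[Mg]Br; formaldehyde, C=O
Why: Copper-catalysed conjugate addition followed by aldol trapping (three-component coupling), in which the vinyl group should enter C3 anti to the C4 isopropyl group and formaldehyde should attack the regio-defined enolate at C2 anti to the new vinyl group, giving the all-trans ketone.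

Step 4
Reactants: 6 (2R,3R,4R)-3-ethenyl-2-(hydroxymethyl)-4-(propan-2-yl)cyclohexan-1-one
Product: 7 (2R,3R,4R)-3-ethenyl-4-(propan-2-yl)-2-({[tri(propan-2-yl)silyl]oxy}methyl)cyclohexan-1-one
Conditions: i-Pr3SiCl, imidazole, DMF, 0 °C → rt
Reagents that add atoms: chlorotri(propan-2-yl)silane, CC(C)[Si](Cl)(C(C)C)C(C)C
Why: Routine silylation of the primary alcohol, with the triisopropylsilyl group chosen because it should survive the ylide of step 5 and the alkoxide of step 6.

Step 5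
Reactants: 7 (2R,3R,4R)-3-ethenyl-4-(propan-2-yl)-2-({[tri(propan-2-yl)silyl]oxy}methyl)cyclohexan-1-one
Product: 8 (3S,4R,5R,6R)-5-ethenyl-6-(propan-2-yl)-4-({[tri(propan-2-yl)silyl]oxy}methyl)-1-oxaspiro[2.5]octane (oxirane CH2 axial, O equatorial)
Conditions: Me3S+ I−, KN(SiMe3)2, THF, −10 → 0 °C
Reagents that add atoms: trimethylsulfonium iodide, C[S+](C)C.[I-]
Why: Corey–Chaykovsky epoxidation, in which the unstabilised sulfonium methylide should add irreversibly along the axial trajectory of the all-equatorial chair (no 1,3-diaxial substituent), placing the new C–C bond axial and the oxygen equatorial and so setting the spiro carbon.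

Step 6
Reactants: 8 (3S,4R,5R,6R)-5-ethenyl-6-(propan-2-yl)-4-({[tri(propan-2-yl)silyl]oxy}methyl)-1-oxaspiro[2.5]octane
Product: 9 (1S,2R,3R,4R)-3-ethenyl-1-{[(4-methoxyphenyl)methoxy]methyl}-4-(propan-2-yl)-2-({[tri(propan-2-yl)silyl]oxy}methyl)cyclohexan-1-ol
Conditions: 4-MeOC6H4CH2OH (3 equiv), NaH (1.5 equiv), DMF, 60 °C; aq. NH4Cl
Reagents that add atoms: (4-methoxyphenyl)methanol, COc1ccc(CO)cc1
Why: Base-mediated SN2 opening of the 2,2-disubstituted oxirane at its CH2 terminus by the alkoxide, which touches no stereocentre and delivers the tertiary alcohol and the protected primary ether in one operation.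

Step 7
Reactants: 9 (1S,2R,3R,4R)-3-ethenyl-1-{[(4-methoxyphenyl)methoxy]methyl}-4-(propan-2-yl)-2-({[tri(propan-2-yl)silyl]oxy}methyl)cyclohexan-1-ol
Product: 10 (1S,2R,3R,4R)-3-ethenyl-2-(hydroxymethyl)-1-{[(4-methoxyphenyl)methoxy]methyl}-4-(propan-2-yl)cyclohexan-1-ol
Conditions: n-Bu4NF, THF, 0 °C → rt; aq. NH4Cl
Reagents that add atoms: none
Why: Fluoride-mediated cleavage of the silyl ether, which should leave the benzylic ether, the alkene and the tertiary alcohol untouched.

Step 8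
Reactants: 10 (1S,2R,3R,4R)-3-ethenyl-2-(hydroxymethyl)-1-{[(4-methoxyphenyl)methoxy]methyl}-4-(propan-2-yl)cyclohexan-1-ol
Product: 11 (1S,2S,5R,6R)-6-ethenyl-2-hydroxy-2-{[(4-methoxyphenyl)methoxy]methyl}-5-(propan-2-yl)cyclohexane-1-carboxylic acid
Conditions: TEMPO (20 mol %), PhI(OAc)2 (2.5 equiv), MeCN/pH 7 buffer, rt
Reagents that add atoms: water, O
Why: Oxoammonium-mediated oxidation of the primary alcohol through the aldehyde hydrate to the acid, which should spare the tertiary alcohol and the alkene, and the all-equatorial C1 centre is the thermodynamic one.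

Step 9
Reactants: 12 2-(bromomethyl)prop-2-enoic acid; 13 2-(trimethylsilyl)ethan-1-ol
Product: 14 2-(trimethylsilyl)ethyl 2-(bromomethyl)prop-2-enoate
Conditions: DCC, DMAP (5 mol %), CH2Cl2, 0 °C
Reagents that add atoms: none
Why: Steglich esterification at low temperature with little DMAP, so that acylation should outrun displacement of the allylic bromide.

Step 10
Reactants: 11 (1S,2S,5R,6R)-6-ethenyl-2-hydroxy-2-{[(4-methoxyphenyl)methoxy]methyl}-5-(propan-2-yl)cyclohexane-1-carboxylic acid; 14 2-(trimethylsilyl)ethyl 2-(bromomethyl)prop-2-enoate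
Product: 16 2-{[2-(trimethylsilyl)ethoxy]carbonyl}prop-2-en-1-yl (1S,2S,5R,6R)-6-ethenyl-2-hydroxy-2-{[(4-methoxyphenyl)methoxy]methyl}-5-(propan-2-yl)cyclohexane-1-carboxylate, via cesium carboxylate 15 (not isolated)
Conditions: Cs2CO3 (0.55 equiv), DMF, 0 °C; then 14, 0 °C → rt
Reagents that add atoms: none
Why: O-alkylation of the carboxylate by the highly reactive allylic bromide (SN2 and SN2' give the same ester), which avoids activating the β-hydroxy acid.

Step 11
Reactants: 16 2-{[2-(trimethylsilyl)ethoxy]carbonyl}prop-2-en-1-yl (1S,2S,5R,6R)-6-ethenyl-2-hydroxy-2-{[(4-methoxyphenyl)methoxy]methyl}-5-(propan-2-yl)cyclohexane-1-carboxylate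
Product: 17 2-(trimethylsilyl)ethyl (5aS,6R,9S,9aS)-9-hydroxy-9-{[(4-methoxyphenyl)methoxy]methyl}-1-oxo-6-(propan-2-yl)-1,3,5a,6,7,8,9,9a-octahydro-2-benzoxepine-4-carboxylate
Conditions: second-generation Hoveyda–Grubbs catalyst RuCl2(H2IMes)(=CH-C6H4-2-O-i-Pr) (5 mol %), toluene (2 mM), 80 °C
Reagents that add atoms: none
Why: Ring-closing metathesis between the vinyl group and the 2-substituted acrylate closes the seven-membered lactone, with the trans-diequatorial arms pre-organised and the ring fixing the C4=C5 geometry.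

Step 12
Reactants: 17 2-(trimethylsilyl)ethyl (5aS,6R,9S,9aS)-9-hydroxy-9-{[(4-methoxyphenyl)methoxy]methyl}-1-oxo-6-(propan-2-yl)-1,3,5a,6,7,8,9,9a-octahydro-2-benzoxepine-4-carboxylate
Product: 18 2-(trimethylsilyl)ethyl (5aS,6R,9S,9aS)-9-hydroxy-9-(hydroxymethyl)-1-oxo-6-(propan-2-yl)-1,3,5a,6,7,8,9,9a-octahydro-2-benzoxepine-4-carboxylate
Conditions: DDQ (1.3 equiv), CH2Cl2/pH 7 buffer (10:1), 0 °C; used at once in step 17
Reagents that add atoms: none
Why: Oxidative cleavage of the 4-methoxybenzyl ether under neutral conditions, which should not disturb the lactone, the enoate or the silylethyl ester.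

Step 13
Reactants: 19 2-bromoprop-2-en-1-ol
Product: 20 [(2-bromoprop-2-en-1-yl)oxy](tert-butyl)dimethylsilane
Conditions: t-BuMe2SiCl, imidazole, CH2Cl2, 0 °C → rt
Reagents that add atoms: tert-butylchlorodimethylsilane, CC(C)(C)[Si](C)(C)Cl
Why: Routine silylation of the primary allylic alcohol.

Step 14
Reactants: 20 [(2-bromoprop-2-en-1-yl)oxy](tert-butyl)dimethylsilane; 21 prop-2-enal (acrolein)
Product: 22 (2E)-4-({[tert-butyl(dimethyl)silyl]oxy}methyl)penta-2,4-dienal
Conditions: Pd(OAc)2 (5 mol %), n-Bu4NCl (1 equiv), NaHCO3 (2.5 equiv), DMF, 40 °C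
Reagents that add atoms: none
Why: Heck coupling of the vinyl bromide with acrolein under phase-transfer (Jeffery) conditions, where syn insertion and syn β-hydride elimination should give the (E)-dienal.

Step 15
Reactants: 22 (2E)-4-({[tert-butyl(dimethyl)silyl]oxy}methyl)penta-2,4-dienal; 23 ethyl 2-(diethoxyphosphoryl)prop-2-enoate
Product: 25 ethyl (2E,4E)-2,6-bis({[tert-butyl(dimethyl)silyl]oxy}methyl)hepta-2,4,6-trienoate, via potassium phosphonate carbanion 24 (not isolated)
Conditions: t-BuMe2SiOH (1.05 equiv), KN(SiMe3)2 (1.0 equiv), THF, −78 °C; 23, −78 °C; then 22, −78 → 0 °C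
Reagents that add atoms: tert-butyldimethylsilanol, CC(C)(C)[Si](C)(C)O
Why: Tandem oxa-Michael addition/Horner–Wadsworth–Emmons olefination on the 2-phosphonoacrylate, in which the silanolate adduct is the stabilised phosphonate anion that should olefinate the enal 1,2 and place the ester trans to the dienyl chain (E).

Step 16
Reactants: 25 ethyl (2E,4E)-2,6-bis({[tert-butyl(dimethyl)silyl]oxy}methyl)hepta-2,4,6-trienoate
Product: 26 (2E,4E)-2,6-bis({[tert-butyl(dimethyl)silyl]oxy}methyl)hepta-2,4,6-trienoic acid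
Conditions: LiOH·H2O (3 equiv), THF/MeOH/H2O (3:1:1), rt; then 0.5 M HCl to pH 4
Reagents that add atoms: lithium hydroxide, [Li+].[OH-]
Why: Saponification of the ethyl ester, which the primary silyl ethers should tolerate at room temperature.

Step 17
Reactants: 26 (2E,4E)-2,6-bis({[tert-butyl(dimethyl)silyl]oxy}methyl)hepta-2,4,6-trienoic acid; 18 2-(trimethylsilyl)ethyl (5aS,6R,9S,9aS)-9-hydroxy-9-(hydroxymethyl)-1-oxo-6-(propan-2-yl)-1,3,5a,6,7,8,9,9a-octahydro-2-benzoxepine-4-carboxylate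
Product: 28 2-(trimethylsilyl)ethyl (5aS,6R,9S,9aS)-9-({[(2E,4E)-2,6-bis({[tert-butyl(dimethyl)silyl]oxy}methyl)hepta-2,4,6-trienoyl]oxy}methyl)-9-hydroxy-1-oxo-6-(propan-2-yl)-1,3,5a,6,7,8,9,9a-octahydro-2-benzoxepine-4-carboxylate, via mixed anhydride 27 (not isolated)
Conditions: 26 (1.3 equiv), 2,4,6-Cl3C6H2COCl, Et3N, THF, 0 °C → rt; then 18, DMAP (1.5 equiv), toluene, 0 °C
Reagents that add atoms: none
Why: Yamaguchi esterification, in which the acylpyridinium should acylate the primary hydroxyl quickly while the tertiary hydroxyl stays free.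

Step 18
Reactants: 28 (triene ester with free C9 hydroxyl)
Product: 29 2-(trimethylsilyl)ethyl (5aS,6R,9S,9aS)-9-({[(2E,4E)-2,6-bis({[tert-butyl(dimethyl)silyl]oxy}methyl)hepta-2,4,6-trienoyl]oxy}methyl)-1-oxo-6-(propan-2-yl)-9-[(triethylsilyl)oxy]-1,3,5a,6,7,8,9,9a-octahydro-2-benzoxepine-4-carboxylate
Conditions: Et3SiOTf, 2,6-lutidine, CH2Cl2, −78 → −40 °C
Reagents that add atoms: triethylsilyl trifluoromethanesulfonate, CC[Si](CC)(CC)OS(=O)(=O)C(F)(F)F
Why: Silylation of the tertiary alcohol with a silyl triflate, which removes the only free hydroxyl before the Lewis-acid-catalysed key step.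

Step 19
Reactants: 29 (triethylsilyl-protected triene ester); 2 but-3-en-2-one
Product: 30 2-(trimethylsilyl)ethyl (5aS,6R,9S,9aS)-9-({[(2E)-3-[(1R,6R)-6-acetyl-3-({[tert-butyl(dimethyl)silyl]oxy}methyl)cyclohex-2-en-1-yl]-2-({[tert-butyl(dimethyl)silyl]oxy}methyl)prop-2-enoyl]oxy}methyl)-1-oxo-6-(propan-2-yl)-9-[(triethylsilyl)oxy]-1,3,5a,6,7,8,9,9a-octahydro-2-benzoxepine-4-carboxylate (cis adduct)
Conditions: 2 (5 equiv), (S)-1-(2-methylphenyl)-3,3-diphenyltetrahydro-1H,3H-pyrrolo[1,2-c][1,3,2]oxazaborole·HNTf2 (20 mol %), CH2Cl2, −78 → −40 °C; Et3N quench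
Reagents that add atoms: none
Why: The protonated oxazaborolidine binds the carbonyl of methyl vinyl ketone and lowers its LUMO, and a concerted, asynchronous, normal-demand [4+2] cycloaddition with the terminal diene (C4–C7) of the trienoate follows. The closest known reaction type is the catalytic enantioselective Diels–Alder reaction of acyclic 1,3-dienes with vinyl ketones under chiral cationic oxazaborolidine catalysis. The cyclohexene is closed intermolecularly, both ring bonds (C1–C6 and C4–C5) forming suprafacially in one event. C1 is set by the catalyst, which exposes one face of the bound enone to the diene, the remote core acting only as the ester alkyl group; C6 is set by endo orientation of the acetyl group, which gives the cis adduct that step 20 corrects to trans. The step needs site selectivity, secured by the fully substituted C2 of the trienoate, which keeps the inner diene out of a reactive s-cis geometry. It also needs regioselectivity, secured because the "ortho" preference of the 1-alkenyl group and the "para" preference of the 3-CH2OSi group both place the acetyl-bearing carbon next to C1, and chemoselectivity, secured because the two trisubstituted enoates are poor dienophiles.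

Step 20
Reactants: 30 (cis adduct)
Product: 31 the (1R,6S)-6-acetyl epimer of 30 (trans ketone)
Conditions: camphor-10-sulfonic acid (10 mol %), toluene, 40 °C; cis isomer recycled
Reagents that add atoms: none
Why: Acid-catalysed enolisation equilibrates only the ketone α-centre towards the diequatorial trans isomer, whereas base is avoided because the doubly allylic C1–H, γ to the enoate, would be at risk.

Step 21
Reactants: 31 (trans ketone)
Product: 32 the (1R,6S)-6-(prop-1-en-2-yl) analogue of 31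
Conditions: Zn, CH2Br2, TiCl4 (pre-formed reagent), THF/CH2Cl2, 0 °C → rt; aq. NaHCO3
Reagents that add atoms: dibromomethane, BrCBr
Why: Takai–Lombardo methylenation is non-basic and ketone-selective, so it should leave the α-centre, the skipped dienoate, the esters and the silyl ethers untouched.

Step 22
Reactants: 32 (isopropenyl compound)
Product: 33 2-(trimethylsilyl)ethyl (5aS,6R,9S,9aS)-9-({[(2E)-3-[(1R,6R)-3-({[tert-butyl(dimethyl)silyl]oxy}methyl)-6-(propan-2-yl)cyclohex-2-en-1-yl]-2-({[tert-butyl(dimethyl)silyl]oxy}methyl)prop-2-enoyl]oxy}methyl)-1-oxo-6-(propan-2-yl)-9-[(triethylsilyl)oxy]-1,3,5a,6,7,8,9,9a-octahydro-2-benzoxepine-4-carboxylate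
Conditions: H2 (1 atm), RhCl(PPh3)3 (10 mol %), benzene, rt
Reagents that add atoms: none
Why: Homogeneous hydrogenation with RhCl(PPh3)3 should reduce the unhindered 1,1-disubstituted alkene much faster than the three trisubstituted alkenes (the carvone-to-carvotanacetone type of selectivity), and no stereocentre is created.

Step 23
Reactants: 33 (fully protected target)
Product: 34 (5aS,6R,9S,9aS)-9-hydroxy-9-({[(2E)-2-(hydroxymethyl)-3-[(1R,6R)-3-(hydroxymethyl)-6-(propan-2-yl)cyclohex-2-en-1-yl]prop-2-enoyl]oxy}methyl)-1-oxo-6-(propan-2-yl)-1,3,5a,6,7,8,9,9a-octahydro-2-benzoxepine-4-carboxylic acid (CNP0361406.2)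
Conditions: (Me2N)3S+ Me3SiF2− (TASF, 6 equiv), DMF/H2O, 0 °C → rt; aq. NH4Cl
Reagents that add atoms: none
Why: Global fluoride-mediated desilylation removes both tert-butyldimethylsilyl ethers, the triethylsilyl ether and the 2-(trimethylsilyl)ethyl ester (β-silyl fragmentation) under weakly basic conditions that the skipped dienoate and the lactone should tolerate.

**Compound list**

1 | 3-methylbutanal | CC(C)CC=O | starting material
2 | but-3-en-2-one (methyl vinyl ketone) | CC(=O)C=C | starting material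
3 | (2R)-5-oxo-2-(propan-2-yl)hexanal | CC(C)[C@H](C=O)CCC(C)=O | intermediate
4 | (4R)-4-(propan-2-yl)cyclohex-2-en-1-one | CC(C)[C@H]1CCC(=O)C=C1 | intermediate
5 | bromomagnesium (3R,4R)-3-ethenyl-4-(propan-2-yl)cyclohex-1-en-1-olate | CC(C)[C@H]1CCC(O[Mg]Br)=C[C@@H]1C=C | intermediate (not isolated)
6 | (2R,3R,4R)-3-ethenyl-2-(hydroxymethyl)-4-(propan-2-yl)cyclohexan-1-one | CC(C)[C@H]1CCC(=O)[C@@H](CO)[C@@H]1C=C | intermediate
7 | (2R,3R,4R)-3-ethenyl-4-(propan-2-yl)-2-({[tri(propan-2-yl)silyl]oxy}methyl)cyclohexan-1-one | CC(C)[C@H]1CCC(=O)[C@@H](CO[Si](C(C)C)(C(C)C)C(C)C)[C@@H]1C=C | intermediate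
8 | (3S,4R,5R,6R)-5-ethenyl-6-(propan-2-yl)-4-({[tri(propan-2-yl)silyl]oxy}methyl)-1-oxaspiro[2.5]octane | CC(C)[C@H]1CC[C@@]2(CO2)[C@@H](CO[Si](C(C)C)(C(C)C)C(C)C)[C@@H]1C=C | intermediate
9 | (1S,2R,3R,4R)-3-ethenyl-1-{[(4-methoxyphenyl)methoxy]methyl}-4-(propan-2-yl)-2-({[tri(propan-2-yl)silyl]oxy}methyl)cyclohexan-1-ol | CC(C)[C@H]1CC[C@@](O)(COCc2ccc(OC)cc2)[C@@H](CO[Si](C(C)C)(C(C)C)C(C)C)[C@@H]1C=C | intermediate
10 | (1S,2R,3R,4R)-3-ethenyl-2-(hydroxymethyl)-1-{[(4-methoxyphenyl)methoxy]methyl}-4-(propan-2-yl)cyclohexan-1-ol | CC(C)[C@H]1CC[C@@](O)(COCc2ccc(OC)cc2)[C@@H](CO)[C@@H]1C=C | intermediate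
11 | (1S,2S,5R,6R)-6-ethenyl-2-hydroxy-2-{[(4-methoxyphenyl)methoxy]methyl}-5-(propan-2-yl)cyclohexane-1-carboxylic acid | CC(C)[C@H]1CC[C@@](O)(COCc2ccc(OC)cc2)[C@@H](C(=O)O)[C@@H]1C=C | intermediate
12 | 2-(bromomethyl)prop-2-enoic acid | OC(=O)C(=C)CBr | starting material
13 | 2-(trimethylsilyl)ethan-1-ol | C[Si](C)(C)CCO | starting material
14 | 2-(trimethylsilyl)ethyl 2-(bromomethyl)prop-2-enoate | C=C(CBr)C(=O)OCC[Si](C)(C)C | intermediate
15 | cesium (1S,2S,5R,6R)-6-ethenyl-2-hydroxy-2-{[(4-methoxyphenyl)methoxy]methyl}-5-(propan-2-yl)cyclohexane-1-carboxylate | CC(C)[C@H]1CC[C@@](O)(COCc2ccc(OC)cc2)[C@@H](C(=O)[O-])[C@@H]1C=C.[Cs+] | intermediate (not isolated)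
16 | 2-{[2-(trimethylsilyl)ethoxy]carbonyl}prop-2-en-1-yl (1S,2S,5R,6R)-6-ethenyl-2-hydroxy-2-{[(4-methoxyphenyl)methoxy]methyl}-5-(propan-2-yl)cyclohexane-1-carboxylate | CC(C)[C@H]1CC[C@@](O)(COCc2ccc(OC)cc2)[C@@H](C(=O)OCC(=C)C(=O)OCC[Si](C)(C)C)[C@@H]1C=C | intermediate
17 | 2-(trimethylsilyl)ethyl (5aS,6R,9S,9aS)-9-hydroxy-9-{[(4-methoxyphenyl)methoxy]methyl}-1-oxo-6-(propan-2-yl)-1,3,5a,6,7,8,9,9a-octahydro-2-benzoxepine-4-carboxylate | CC(C)[C@H]1CC[C@@](O)(COCc3ccc(OC)cc3)[C@H]2C(=O)OCC(C(=O)OCC[Si](C)(C)C)=C[C@H]12 | intermediate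
18 | 2-(trimethylsilyl)ethyl (5aS,6R,9S,9aS)-9-hydroxy-9-(hydroxymethyl)-1-oxo-6-(propan-2-yl)-1,3,5a,6,7,8,9,9a-octahydro-2-benzoxepine-4-carboxylate | CC(C)[C@H]1CC[C@@](O)(CO)[C@H]2C(=O)OCC(C(=O)OCC[Si](C)(C)C)=C[C@H]12 | intermediate
19 | 2-bromoprop-2-en-1-ol | OCC(Br)=C | starting material
20 | [(2-bromoprop-2-en-1-yl)oxy](tert-butyl)dimethylsilane | CC(C)(C)[Si](C)(C)OCC(Br)=C | intermediate
21 | prop-2-enal (acrolein) | C=CC=O | starting material
22 | (2E)-4-({[tert-butyl(dimethyl)silyl]oxy}methyl)penta-2,4-dienal | O=C/C=C/C(=C)CO[Si](C)(C)C(C)(C)C | intermediate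
23 | ethyl 2-(diethoxyphosphoryl)prop-2-enoate | CCOC(=O)C(=C)P(=O)(OCC)OCC | starting material
24 | potassium carbanion of ethyl 3-{[tert-butyl(dimethyl)silyl]oxy}-2-(diethoxyphosphoryl)propanoate | CCOC(=O)[C-](CO[Si](C)(C)C(C)(C)C)P(=O)(OCC)OCC.[K+] | intermediate (not isolated)
25 | ethyl (2E,4E)-2,6-bis({[tert-butyl(dimethyl)silyl]oxy}methyl)hepta-2,4,6-trienoate | CCOC(=O)/C(CO[Si](C)(C)C(C)(C)C)=C/C=C/C(=C)CO[Si](C)(C)C(C)(C)C | intermediate
26 | (2E,4E)-2,6-bis({[tert-butyl(dimethyl)silyl]oxy}methyl)hepta-2,4,6-trienoic acid | OC(=O)/C(CO[Si](C)(C)C(C)(C)C)=C/C=C/C(=C)CO[Si](C)(C)C(C)(C)C | intermediate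
27 | mixed anhydride of 26 with 2,4,6-trichlorobenzoic acid | O=C(OC(=O)c1c(Cl)cc(Cl)cc1Cl)/C(CO[Si](C)(C)C(C)(C)C)=C/C=C/C(=C)CO[Si](C)(C)C(C)(C)C | intermediate (not isolated)
28 | 2-(trimethylsilyl)ethyl (5aS,6R,9S,9aS)-9-({[(2E,4E)-2,6-bis({[tert-butyl(dimethyl)silyl]oxy}methyl)hepta-2,4,6-trienoyl]oxy}methyl)-9-hydroxy-1-oxo-6-(propan-2-yl)-1,3,5a,6,7,8,9,9a-octahydro-2-benzoxepine-4-carboxylate | CC(C)[C@H]1CC[C@@](O)(COC(=O)/C(CO[Si](C)(C)C(C)(C)C)=C/C=C/C(=C)CO[Si](C)(C)C(C)(C)C)[C@H]2C(=O)OCC(C(=O)OCC[Si](C)(C)C)=C[C@H]12 | intermediate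
29 | 9-O-triethylsilyl ether of 28 | CC(C)[C@H]1CC[C@@](O[Si](CC)(CC)CC)(COC(=O)/C(CO[Si](C)(C)C(C)(C)C)=C/C=C/C(=C)CO[Si](C)(C)C(C)(C)C)[C@H]2C(=O)OCC(C(=O)OCC[Si](C)(C)C)=C[C@H]12 | intermediate
30 | cis Diels–Alder adduct, (1R,6R)-6-acetylcyclohex-2-en-1-yl propenoate (full name in step 19) | CC(C)[C@H]1CC[C@@](O[Si](CC)(CC)CC)(COC(=O)/C(=C/[C@H]2C=C(CO[Si](C)(C)C(C)(C)C)CC[C@H]2C(C)=O)CO[Si](C)(C)C(C)(C)C)[C@H]2C(=O)OCC(C(=O)OCC[Si](C)(C)C)=C[C@H]12 | intermediate
31 | trans ketone, (1R,6S)-6-acetyl epimer of 30 | CC(C)[C@H]1CC[C@@](O[Si](CC)(CC)CC)(COC(=O)/C(=C/[C@H]2C=C(CO[Si](C)(C)C(C)(C)C)CC[C@@H]2C(C)=O)CO[Si](C)(C)C(C)(C)C)[C@H]2C(=O)OCC(C(=O)OCC[Si](C)(C)C)=C[C@H]12 | intermediate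
32 | (1R,6S)-6-(prop-1-en-2-yl) analogue of 31 | CC(C)[C@H]1CC[C@@](O[Si](CC)(CC)CC)(COC(=O)/C(=C/[C@H]2C=C(CO[Si](C)(C)C(C)(C)C)CC[C@@H]2C(C)=C)CO[Si](C)(C)C(C)(C)C)[C@H]2C(=O)OCC(C(=O)OCC[Si](C)(C)C)=C[C@H]12 | intermediate
33 | fully protected target, (1R,6R)-6-(propan-2-yl) compound (full name in step 22) | CC(C)[C@H]1CC[C@@](O[Si](CC)(CC)CC)(COC(=O)/C(=C/[C@H]2C=C(CO[Si](C)(C)C(C)(C)C)CC[C@@H]2C(C)C)CO[Si](C)(C)C(C)(C)C)[C@H]2C(=O)OCC(C(=O)OCC[Si](C)(C)C)=C[C@H]12 | intermediate
34 | (5aS,6R,9S,9aS)-9-hydroxy-9-({[(2E)-2-(hydroxymethyl)-3-[(1R,6R)-3-(hydroxymethyl)-6-(propan-2-yl)cyclohex-2-en-1-yl]prop-2-enoyl]oxy}methyl)-1-oxo-6-(propan-2-yl)-1,3,5a,6,7,8,9,9a-octahydro-2-benzoxepine-4-carboxylic acid | CC(C)[C@H]1CC[C@@](O)(COC(=O)/C(=C/[C@H]2C=C(CO)CC[C@@H]2C(C)C)CO)[C@H]2C(=O)OCC(C(=O)O)=C[C@H]12 | target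

**Totals and risks**

Total step count: 23. Longest linear sequence: 18 steps (steps 1–8, 10–12, 17–23).

Step 19 (key step). The ester-conjugated diene is a weak partner, so the cycloaddition may be slow relative to polymerisation of the enone; the many carbonyl groups may sequester the boron catalyst; and facial discrimination on the remote diene may be poor. Fallback: from 29, an iminium-catalysed Diels–Alder reaction with acrolein 21 is run with (2S,5S)-5-benzyl-2-tert-butyl-3-methylimidazolidin-4-one trifluoroacetate (20 mol %) in MeCN/H2O at −20 °C. This should give the cis-formyl cycloadduct F1 with the same regiochemistry and endo preference. Chemoselective methyl transfer with MeTi(O-i-Pr)3 in THF at −40 °C would give the 1-hydroxyethyl compound F2 (carbinol epimers), and Dess–Martin oxidation (NaHCO3, CH2Cl2) returns the route at ketone 30.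

Step 15. The silanolate may attack phosphorus or the ester carbonyl rather than add to the acrylate; retro-Michael loss of silanolate may lead to polymerisation of the phosphonoacrylate; and E/Z control of the trisubstituted alkene may be incomplete. Fallback: from 22, a Morita–Baylis–Hillman reaction with ethyl acrylate (DABCO, neat, rt) should give the racemic doubly allylic alcohol, ethyl 2-[(2E)-1-hydroxy-4-({[tert-butyl(dimethyl)silyl]oxy}methyl)penta-2,4-dien-1-yl]prop-2-enoate F3. Perrhenate-catalysed 1,3-transposition (Ph3SiOReO3, Et2O, 0 °C) is driven to the conjugated primary alcohol, ethyl (2E,4E)-6-({[tert-butyl(dimethyl)silyl]oxy}methyl)-2-(hydroxymethyl)hepta-2,4,6-trienoate F4. Silylation (t-BuMe2SiCl, imidazole) returns the route at 25.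

Step 17. Acylation of the neopentyl-type primary hydroxyl may be slow enough for intramolecular acyl transfer from the seven-membered lactone to that hydroxyl (contraction to a γ-lactone) to compete, and this is also the reason 18 is not stored. Fallback: from 18, Mitsunobu cyclodehydration (PPh3, DIAD, toluene, 0 °C → rt) should convert the 1,2-diol, with retention at C9, into the spiro-oxirane 2-(trimethylsilyl)ethyl (5aS,6R,9S,9aS)-1-oxo-6-(propan-2-yl)-1,5a,6,7,8,9a-hexahydro-3H-spiro[2-benzoxepine-9,2'-oxirane]-4-carboxylate F5. The oxirane is then opened at its CH2 terminus by acid 26 as the nucleophile (catalytic Cs2CO3, DMF, 50 °C), which returns the route at 28 without ever exposing a free primary hydroxyl to an acylating agent.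

**Further compounds**

F1 | step 19 | cis-formyl cycloadduct, the (1R,6R)-6-formyl analogue of 30 | CC(C)[C@H]1CC[C@@](O[Si](CC)(CC)CC)(COC(=O)/C(=C/[C@H]2C=C(CO[Si](C)(C)C(C)(C)C)CC[C@H]2C=O)CO[Si](C)(C)C(C)(C)C)[C@H]2C(=O)OCC(C(=O)OCC[Si](C)(C)C)=C[C@H]12
F2 | step 19 | 6-(1-hydroxyethyl) analogue of 30 (carbinol epimers) | CC(C)[C@H]1CC[C@@](O[Si](CC)(CC)CC)(COC(=O)/C(=C/[C@H]2C=C(CO[Si](C)(C)C(C)(C)C)CC[C@H]2C(C)O)CO[Si](C)(C)C(C)(C)C)[C@H]2C(=O)OCC(C(=O)OCC[Si](C)(C)C)=C[C@H]12
F3 | step 15 | ethyl 2-[(2E)-1-hydroxy-4-({[tert-butyl(dimethyl)silyl]oxy}methyl)penta-2,4-dien-1-yl]prop-2-enoate (racemic) | CCOC(=O)C(=C)C(O)/C=C/C(=C)CO[Si](C)(C)C(C)(C)C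
F4 | step 15 | ethyl (2E,4E)-6-({[tert-butyl(dimethyl)silyl]oxy}methyl)-2-(hydroxymethyl)hepta-2,4,6-trienoate | CCOC(=O)/C(CO)=C/C=C/C(=C)CO[Si](C)(C)C(C)(C)C
F5 | step 17 | 2-(trimethylsilyl)ethyl (5aS,6R,9S,9aS)-1-oxo-6-(propan-2-yl)-1,5a,6,7,8,9a-hexahydro-3H-spiro[2-benzoxepine-9,2'-oxirane]-4-carboxylate | CC(C)[C@H]1CC[C@@]3(CO3)[C@H]2C(=O)OCC(C(=O)OCC[Si](C)(C)C)=C[C@H]12
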